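(All runs come from a simulation from invented constants; noise was put on by code.)

If the E that goes missing from the readings sits in a bis adduct L, two sums hold in a closed flask: E, G and L add up to the E charged, and the Z taken up equals G plus twice L. So you can reckon cL and cZ from any reading.

| flask | E | Z | remark | time |
|---|---|---|---|---|
| south-east | 0.30 M | 0.082 M | run made earlier |  |
| south | 0.30 M | 0.38 M | run made earlier |  |
| east | 0.30 M | 0.98 M | run made earlier |  |
| north-west | 0.38 M | 0.30 M | run made earlier |  |
| red | 0.30 M | 0.500 M |  | 12 h |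
| violet | 0.30 M | 0.300 M |  | 12 h |
| teal | 0.20 M | 0.100 M |  | 12 h |
| ochre | 0.080 M | 1.00 M |  | 12 h |
| grey | 1.2 M | 1.20 M |  | 12 h |

| run | time / h | G / % | E / % |
|---|---|---|---|
| south-east | 1.00 | 13.0 | 86.2 |
| south-east | 3.00 | 20.5 | 76.6 |
| south-east | 6.00 | 24.0 | 75.0 |
| south-east | 8.00 | 24.3 | 74.6 |
| south-east | 12.0 | 24.8 | 74.1 |
| south | 1.00 | 39.7 | 48.8 |
| south | 3.00 | 53.9 | 24.7 |
| south | 6.00 | 67.5 | 13.3 |
| south | 8.00 | 72.4 | 9.8 |
| south | 12.0 | 78.7 | 6.1 |
| east | 1.00 | 45.7 | 14.3 |
| east | 2.00 | 44.2 | 2.9 |
| east | 3.00 | 43.6 | 1.2 |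
| east | 6.00 | 43.3 | 0 |
| east | 12.0 | 44.1 | 0 |
| north-west | 1.00 | 34.2 | 60.4 |
| north-west | 3.00 | 49.7 | 41.8 |
| north-west | 6.00 | 58.6 | 32.9 |
| north-west | 8.00 | 63.9 | 30.1 |
| north-west | 12.0 | 68.4 | 27.5 |

(standard deviation of a reading: 0.5 percentage points)



- the flasks by amount of G, in percent of the E charged, highest first, at 12 h (red / violet / teal / ochre / grey)
- the same order at 2.5 h (red / violet / teal / ochre / grey)
- the amount of G, in percent of the E charged of the flask you put first, at 12 h
- the amount of G, in percent of the E charged of the flask you put last, at 12 h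

Ochre looks like the east run, with 1.00 M of Z against 0.98 M. East has E at 0% by 6.00 h, and at 12.0 h it holds G at 44.1% and, by the sum, L at 55.9%.

The plain ratio cL/(cG·cZ) is 2.47 /M there. At the end of the south run, where L is 15.2%, it is larger than that, 3.66 /M. So my own guess is that each Z taken up sets free one by-product J, whose amount is then the Z taken up: 0.468 M in east, 0.327 M in south.

The exchange quotient 1.16, that is cL·cJ over cG·cZ, an apparent equilibrium constant, reads so in east and 1.20 in south.

With the quotient held, L over G equals it times cZ/cJ. East ends with cZ/cJ at 1.09. Ochre has 0.080 M of E against 0.30 M, so even with all its E as L, cZ/cJ is 5.25, more than in east. Setting E in ochre to 0% as in east, and solving the two sums with the quotient, I commit to G at 13.2% in ochre.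

The forecast gives grey > violet > red > teal > ochre at 12 h and grey > red > violet > ochre > teal at 2.5 h, with 86% (78% to 93%) for the first flask and 31% (24% to 41%) for the last. For ochre its grounds are “Ochre: Z large”, with its bis adduct, here L, at 2.3 times G. My ochre figure is lower than its range.

The flasks give grey > violet > red > teal > ochre at 12 h and grey > red > violet > teal > ochre at 2.5 h, with grey at 91.9% and ochre at 12.8%, which ten times the time leaves as it is.

    E + Z → G + J (k = 0.0430 /M/min)
    Z + G ⇌ L + J (K = 1.20, k = 0.0280 /M/min)

In grey, the forward half-life of G through Z + G → L + J, that step's forward rate taken alone, is 0.78 h at 0.312 h, shorter than the 12 h allowed, while G is then made 2.74 times faster than it is used up, each step taken net. At 12.0 h grey holds L at 2.84%, and its exchange quotient reads 1.26.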